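We begin from a count that we take to hold in the teal flask at every moment: each target formed uses one nucleophile and puts one free base out of action, or, once free base is lacking, sends one more nucleophile into protonated nucleophile.

| flask | electrophile | nucleophile | free base | remark | time |
|---|---|---|---|---|---|
| teal | 1.5 M | 1.35 M | 1.5 M | the very flask that is asked about, followed so far |  |
| ochre | 1.5 M | 2 M | 1.5 M | run made earlier |  |
| flask | 1.5 M | 1.35 M | 1.50 M |  | 12 min |

| run | time / min | electrophile / % | target / % |
|---|---|---|---|
| teal | 0.200 | 80.0 | 18.8 |
| teal | 0.417 | 66.1 | 32.8 |
| teal | 1.00 | 44.4 | 52.9 |
| teal | 2.50 | 25.1 | 69.7 |
| ochre | 1.50 | 20.2 | 78.0 |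
| ochre | 4.00 | 4.7 | 92.6 |
| ochre | 8.00 | 0.3 | 95.4 |
| ochre | 12.0 | 0 | 95.8 |

(readings scatter by 0.5 percentage points)

- part of the electrophile that has reacted at 12 min
- share of the unused nucleophile that is free and not bound as protonated nucleophile, at 12 min

- what was read earlier has a scatter of 0.5 percentage points, one standard deviation
- what has gone from electrophile into another species counts as reacted, even if it can come back
- the earlier runs do not show how much of nucleophile is bound; that part of a forecast is a guess

That count makes one difference stay constant while free base lasts, the base margin, free base charged minus nucleophile charged, 0.150 M. We treat the taking-up by free base as instantaneous beside target formation. In the first instants of the teal run, at 0.200 min, target reads 18.8%, so about 0.282 M of free base has gone. By 2.50 min target reads 69.7%, which leaves 0.304 M of nucleophile beside 0.454 M of free base, while 5.20% of the electrophile is in neither column. In the teal flask the nucleophile is the limiting reagent, charged below the electrophile, so our count caps target at 90.0% of the electrophile charged, and electrophile reacted beyond that cap has to go the way of the part that is in neither column. At that cap our count puts free base at 10.0% of its charge. We therefore expect the free share of the unused nucleophile to stand high, with free base still present at that point, because free base charged is more than nucleophile charged.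

The forecast gave 94.5% for the electrophile reacted and 80% for the free share of the unused nucleophile, holding that “the nucleophile seems weakly basic and mostly free”. Our count gives no figure for that share, but we lean above the forecast on it.

    acid set free + free base ⇌ salt of the base, settled at all times (K = 1600 L mol⁻¹)
    electrophile + nucleophile → acid set free + target (k = 0.910 L mol⁻¹ min⁻¹)
    nucleophile + acid set free ⇌ protonated nucleophile, settled at all times (K = 20.0 L mol⁻¹)
    acid set free → by-product carried off (k = 0.840 min⁻¹)
    electrophile ⇌ dormant form (K = 5.20, k = 0.0420 min⁻¹)

The flask gives 94.1% for the electrophile reacted and 94.1% for the free share of the unused nucleophile, the share standing 14 percentage points above the forecast. In this flask at 12.0 min protonated nucleophile stands at 0.00414 M, and free base minus nucleophile is 0.184 M against the margin of 0.150 M. A neighbour flask, the same but charged with 0.90 M of free base, has a margin of −0.450 M, and at 12.0 min its free base is down to 2.70% of its charge, with 68.9% of its unused nucleophile free.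

(Readings and results stem from a simulated flask on assumed constants, and the scatter is random.)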